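All runs were generated by integration for an exercise; noise was put on by code.

Slowness is what the flask will show for most of its 80 min, and this note explains why that stretch should be left alone.

| flask | electrophile | nucleophile | remark | time |
|---|---|---|---|---|
| cedar | 0.75 M | 1.35 M (in portions, 3) | run made earlier; portions every 40 s |  |
| maple | 1.1 M | 1.35 M (in portions, 3) | run made earlier; portions every 40 s |  |
| ash | 1.5 M | 2 M (in portions, 3) | run made earlier; portions every 40 s |  |
| flask | 1.5 M | 1.35 M (in portions, 3) | the portions of nucleophile follow each other after 40 s, the first at the start | 80 min |

| run | time / min | electrophile / % | product / % |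
|---|---|---|---|
| cedar | 6.00 | 10.3 | 91.1 |
| cedar | 10.0 | 5.8 | 93.8 |
| cedar | 15.0 | 4.2 | 95.1 |
| cedar | 25.0 | 2.3 | 97.7 |
| cedar | 30.0 | 1.4 | 97.5 |
| cedar | 50.0 | 0.4 | 99.0 |
| cedar | 80.0 | 0 | 99.9 |
| maple | 12.0 | 26.8 | 73.8 |
| maple | 25.0 | 21.7 | 79.7 |
| maple | 30.0 | 19.2 | 80.3 |
| maple | 50.0 | 15.4 | 83.1 |
| maple | 60.0 | 14.4 | 84.7 |
| maple | 80.0 | 11.6 | 87.1 |
| ash | 15.0 | 19.9 | 79.3 |
| ash | 30.0 | 14.7 | 83.9 |
| ash | 50.0 | 11.9 | 88.4 |
| ash | 60.0 | 10.5 | 90.3 |
| ash | 80.0 | 8.5 | 90.5 |

(each reading ± 0.5 percentage points)

- what may be going on: nucleophile + acid set free <-> protonated nucleophile; nucleophile <-> dormant form; electrophile + nucleophile -> acid set free + product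
- the reaction counts as stopped when no species that holds the electrophile changes by six tenths of a point or more over the second half of the time

1. the state of affairs at 80 min: stopped, and by what, or still going (all of the electrophile has reacted / forward and back rates have come level / it is still moving)
2. part of the electrophile gone at 80 min
3. the product standing at 80 min, as a percentage of the electrophile charged
4. amount of product if the flask were left three thousand times as long, in percent of the electrophile charged

The flask holds 1.35 M of nucleophile, less than its 1.5 M of electrophile, so the nucleophile is the limiting reagent. One nucleophile molecule meets either electrophile, giving product and one acid, or acid, becoming protonated nucleophile. During the quick rush each product therefore ties up a second nucleophile, and the rush in the flask should end when half of the charge has become product, at 45.0 % of the electrophile charged.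

After that, a protonated nucleophile has to let go, and the freed molecule again chooses between electrophile and acid. Its chance per minute of ending as product, the escape rate, should go as c(electrophile)/c(acid set free). The late ash readings, with product near 1.35 M, give the factor k_esc = 0.0118 /min, the escape constant: escape rate times c(acid set free)/c(electrophile). This reckoning counts protonated nucleophile as charge less product, and acid as product less protonated nucleophile, setting free nucleophile and dormant form aside.

The forecast says it is still moving, with 73 % gone, 73 % product and 90 % in the long run: “Ultimately all the nucleophile is consumed”. At that 73 %, my escape rate for the flask is 0.00569 /min, a half-life of 122 min, longer than 80 min. So the flask should be left stirring, with nothing added, and its slow drift taken as reaction.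

The flask's answer is that it is still moving, with 72.4 % gone, 72.4 % product and 90.0 % in the long run.

    nucleophile + acid set free ⇌ protonated nucleophile, settled at all times (K = 530 /M)
    nucleophile ⇌ dormant form (K = 0.990, k = 0.0350 /s)
    electrophile + nucleophile → acid set free + product (k = 0.100 /M/s)

Over the second half, a share in the flask still moved by 5.5 percentage points. At 80.0 min, k_esc gives the flask an escape rate of 0.00593 /min, with 0.262 M of protonated nucleophile still waiting. For a neighbouring flask, charged with 0.34 M of nucleophile, k_esc gives a faster escape rate at 80.0 min, 0.0411 /min. The protonated nucleophile of that neighbouring flask stands at 0.00302 M, and its product at 22.5 %.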